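**Retrosynthetic overview**

1. Last step: the C3–C4 bond (giving quaternary C3, its vinyl group and the E‑C4=C5 alkene) is made by a copper hydride‑catalysed enantioselective hydroallylation of a terminal alkyne (ring + C4–C8) with an (E)‑γ,γ‑disubstituted allylic phosphate (C1–C3 + C15–C22).
2. Phosphate half: C18–C19 by Negishi coupling of a homoallylic alkylzinc with a 2‑bromoalkene; the C1–C3 head by acetylide alkylation, then zirconium‑catalysed methylalumination and formaldehyde.
3. Alkyne half: C8–C9 by copper‑catalysed conjugate addition of a C5 Grignard reagent to (R)‑4,4,5‑trimethylcyclohexenone, then enolate methylation (C10) and methylation through the kinetic enol triflate (C11).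
4. The three acyclic CH(CH3) centres (C6, C17, C21) all come from (S)‑ or (R)‑3‑methylpent‑4‑yn‑1‑ol, made by asymmetric hydrogenation of α‑methylene‑γ‑butyrolactone and one‑pot reduction/alkyne homologation.
5. Ring order: the only ring (cyclohexene C9–C14) is made first in its branch by acid‑catalysed annulation of isobutyraldehyde with methyl vinyl ketone; C13 is then set by a desymmetrising methyl addition to the derived dienone.

Atom labels follow the target SMILES from left to right: C1=C2 vinyl, C3 quaternary, C4=C5, C6, C7, C8, ring C9 (chain), C10 (Me), C11 (Me), C12 (H), C13 (Me), C14 (Me2), then C15, C16, C17, C18 (=CH2), C19, C20, C21, C22 (=CH2, Me). The target is 3S,6S,9R,10R,13R,17R,21R with a 4E alkene.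

Assumption: each chiral ligand antipode named is taken to be the one that gives the configuration drawn; if the observed sense is opposite, the mirror‑image ligand is used and nothing else changes.

**Route**

Step 1
Reactants: 1 3-methylideneoxolan-2-one (α-methylene-γ-butyrolactone)
Product: 2 (3S)-3-methyloxolan-2-one
Conditions: H2 (100 atm), Ru2Cl4[(R)-BINAP]2·NEt3 (0.5 mol%), CH2Cl2, 50 °C
Reagents that add atoms: none
Why: Noyori-type asymmetric hydrogenation; the lactone carbonyl binds divalent ruthenium and the BINAP pocket delivers H2 to one alkene face, setting the future C6 centre (S, about 95% ee).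

Step 2
Reactants: 2 (3S)-3-methyloxolan-2-one
Product: 4 (3S)-3-methylpent-4-yn-1-ol, via lactol 3 (not isolated)
Conditions: i-Bu2AlH (1.05 equiv), CH2Cl2, −78 °C; then MeOH, K2CO3, dimethyl (1-diazo-2-oxopropyl)phosphonate, 0 °C → rt
Reagents that add atoms: dimethyl (1-diazo-2-oxopropyl)phosphonate, CC(=O)C(=[N+]=[N-])P(=O)(OC)OC
Why: Partial reduction to the lactol followed by Seyferth–Gilbert homologation in its Ohira–Bestmann form on the open hydroxy aldehyde; the mild carbonate base leaves the α-methyl centre intact.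

Step 3
Reactants: 4 (3S)-3-methylpent-4-yn-1-ol
Product: 5 (3S)-5-bromo-3-methylpent-1-yne
Conditions: CBr4, PPh3, CH2Cl2, 0 °C
Reagents that add atoms: carbon tetrabromide, BrC(Br)(Br)Br
Why: Appel reaction at the primary carbinol; the stereocentre is not involved.

Step 4
Reactants: 5 (3S)-5-bromo-3-methylpent-1-yne
Product: 7 [(3S)-5-bromo-3-methylpent-1-yn-1-yl]tri(propan-2-yl)silane, via lithium acetylide 6 (not isolated)
Conditions: LiN(i-Pr)2 (1.05 equiv), THF, −78 °C; then i-Pr3SiOTf, −78 → 0 °C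
Reagents that add atoms: triisopropylsilyl trifluoromethanesulfonate, CC(C)[Si](OS(=O)(=O)C(F)(F)F)(C(C)C)C(C)C
Why: Acetylide formation and C-silylation are much faster at −78 °C than any attack of the amide base on the primary bromide; the bulky silyl group masks the acidic C–H for the organomagnesium and MeLi steps.

Step 5
Reactants: 8 2-methylpropanal; 9 but-3-en-2-one
Product: 10 4,4-dimethylcyclohex-2-en-1-one
Conditions: H2SO4 (cat.), PhH, 45 °C then reflux (Dean–Stark)
Reagents that add atoms: none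
Why: Acid-catalysed Michael addition and intramolecular aldol condensation (Robinson-type annulation) build the six-membered ring with the gem-dimethyl carbon C14.

Step 6
Reactants: 10 4,4-dimethylcyclohex-2-en-1-one
Product: 11 4,4-dimethylcyclohexa-2,5-dien-1-one
Conditions: DDQ, dioxane, reflux
Reagents that add atoms: none
Why: DDQ dehydrogenation of the saturated α,β-positions; the quaternary carbon blocks aromatisation.

Step 7
Reactants: 11 4,4-dimethylcyclohexa-2,5-dien-1-one
Product: 13 (5R)-4,4,5-trimethylcyclohex-2-en-1-one, via methylzinc dienolate 12 (not isolated)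
Conditions: Me2Zn (1.5 equiv), Cu(OTf)2 (2 mol%), (S,R,R)-BINOL bis(1-phenylethyl)amine phosphoramidite (4 mol%), toluene, −25 °C; aq NH4Cl
Reagents that add atoms: dimethylzinc, C[Zn]C
Why: Copper-catalysed enantioselective conjugate addition desymmetrises the dienone; the ligand picks one enantiotopic face to set C13 (R), and the zinc dienolate cannot add a second methyl.

Step 8
Reactants: 7 [(3S)-5-bromo-3-methylpent-1-yn-1-yl]tri(propan-2-yl)silane; 13 (5R)-4,4,5-trimethylcyclohex-2-en-1-one
Product: 15 trimethyl{[(3R,5R)-4,4,5-trimethyl-3-{(3S)-3-methyl-5-[tri(propan-2-yl)silyl]pent-4-yn-1-yl}cyclohex-1-en-1-yl]oxy}silane, via Grignard reagent 14 (not isolated)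
Conditions: 7, Mg, THF, 40 °C; then CuI·2LiCl (10 mol%), Me3SiCl (2 equiv), 13, THF, −40 °C
Reagents that add atoms: chlorotrimethylsilane, C[Si](C)(C)Cl
Why: Chlorosilane-accelerated copper-catalysed conjugate addition; axial attack on the half-chair that keeps the C13 methyl pseudo-equatorial comes from the face opposite the pseudo-axial gem-methyl, placing the chain trans to the C13 methyl and setting C9 (R).

Step 9
Reactants: 15 trimethyl{[(3R,5R)-4,4,5-trimethyl-3-{(3S)-3-methyl-5-[tri(propan-2-yl)silyl]pent-4-yn-1-yl}cyclohex-1-en-1-yl]oxy}silane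
Product: 17 (2R,3R,5R)-2,4,4,5-tetramethyl-3-{(3S)-3-methyl-5-[tri(propan-2-yl)silyl]pent-4-yn-1-yl}cyclohexan-1-one, via lithium enolate 16 (not isolated)
Conditions: MeLi (1.05 equiv), THF, 0 °C; then MeI, DMPU, −78 → 0 °C
Reagents that add atoms: iodomethane, CI
Why: Regiospecific enolate generation from the silyl enol ether and alkylation anti to the adjacent C9 chain give the 2,3-trans ketone, setting C10 (R); this is also the thermodynamically favoured epimer.

Step 10
Reactants: 17 (2R,3R,5R)-2,4,4,5-tetramethyl-3-{(3S)-3-methyl-5-[tri(propan-2-yl)silyl]pent-4-yn-1-yl}cyclohexan-1-one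
Product: 19 (3R,5R,6R)-3,4,4,6-tetramethyl-5-{(3S)-3-methyl-5-[tri(propan-2-yl)silyl]pent-4-yn-1-yl}cyclohex-1-en-1-yl trifluoromethanesulfonate, via lithium enolate 18 (not isolated)
Conditions: LiN(i-Pr)2, THF, −78 °C; then PhNTf2, −78 → 0 °C; aq NH4Cl
Reagents that add atoms: N-phenylbis(trifluoromethanesulfonimide), O=S(=O)(N(c1ccccc1)S(=O)(=O)C(F)(F)F)C(F)(F)F
Why: Kinetic deprotonation takes the CH2 (C12) rather than the hindered CH(CH3) (C10), so enolate O-sulfonylation fixes the alkene at C11=C12 without touching C10.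

Step 11
Reactants: 19 (3R,5R,6R)-3,4,4,6-tetramethyl-5-{(3S)-3-methyl-5-[tri(propan-2-yl)silyl]pent-4-yn-1-yl}cyclohex-1-en-1-yl trifluoromethanesulfonate
Product: 20 {(3S)-3-methyl-5-[(1R,2R,5R)-2,3,5,6,6-pentamethylcyclohex-3-en-1-yl]pent-1-yn-1-yl}tri(propan-2-yl)silane
Conditions: MeMgBr (1.5 equiv), Fe(acac)3 (5 mol%), THF/NMP, −30 → 0 °C
Reagents that add atoms: methylmagnesium bromide, C[Mg]Br
Why: Iron-catalysed Kumada-type cross-coupling of the alkenyl triflate installs the C11 methyl with the alkene position retained; the silyl alkyne is inert.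

Step 12
Reactants: 20 {(3S)-3-methyl-5-[(1R,2R,5R)-2,3,5,6,6-pentamethylcyclohex-3-en-1-yl]pent-1-yn-1-yl}tri(propan-2-yl)silane
Product: 21 (3R,5R,6R)-1,3,4,4,6-pentamethyl-5-[(3S)-3-methylpent-4-yn-1-yl]cyclohex-1-ene
Conditions: Bu4NF, THF, 0 °C → rt
Reagents that add atoms: none
Why: Fluoride-induced protodesilylation frees the terminal alkyne; nothing else in the hydrocarbon reacts.

Step 13
Reactants: 1 3-methylideneoxolan-2-one
Product: 22 (3R)-3-methyloxolan-2-one
Conditions: H2 (100 atm), Ru2Cl4[(S)-BINAP]2·NEt3 (0.5 mol%), CH2Cl2, 50 °C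
Reagents that add atoms: none
Why: The same asymmetric hydrogenation with the mirror-image ligand gives the R lactone, the source of C17 and C21.

Step 14
Reactants: 22 (3R)-3-methyloxolan-2-one
Product: 24 (3R)-3-methylpent-4-yn-1-ol, via lactol 23 (not isolated)
Conditions: i-Bu2AlH (1.05 equiv), CH2Cl2, −78 °C; then MeOH, K2CO3, dimethyl (1-diazo-2-oxopropyl)phosphonate, 0 °C → rt
Reagents that add atoms: dimethyl (1-diazo-2-oxopropyl)phosphonate, CC(=O)C(=[N+]=[N-])P(=O)(OC)OC
Why: Lactol formation and Ohira–Bestmann (Seyferth–Gilbert) homologation as in step 2, with the stereocentre retained.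

Step 15
Reactants: 24 (3R)-3-methylpent-4-yn-1-ol
Product: 26 (3R)-3,4-dimethylpent-4-en-1-ol, via alkenylalane 25 (not isolated)
Conditions: AlMe3 (3 equiv), Cp2ZrCl2 (0.25 equiv), CH2Cl2, 0 °C → rt; then 3 M HCl, 0 °C
Reagents that add atoms: trimethylaluminium, C[Al](C)C
Why: Negishi zirconium-catalysed carboalumination adds methyl to the internal alkyne carbon (syn), and protonolysis of the C–Al bond leaves the isopropenyl group (C22) next to the untouched C21 centre.

Step 16
Reactants: 26 (3R)-3,4-dimethylpent-4-en-1-ol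
Product: 27 (3R)-5-iodo-2,3-dimethylpent-1-ene
Conditions: I2, PPh3, imidazole, CH2Cl2, 0 °C
Reagents that add atoms: iodine, II
Why: Appel-type iodination of the primary alcohol under neutral conditions that spare the alkene.

Step 17
Reactants: 24 (3R)-3-methylpent-4-yn-1-ol
Product: 28 (3R)-5-bromo-3-methylpent-1-yne
Conditions: CBr4, PPh3, CH2Cl2, 0 °C
Reagents that add atoms: carbon tetrabromide, BrC(Br)(Br)Br
Why: Appel reaction at the primary carbinol; the stereocentre is not involved.

Step 18
Reactants: 28 (3R)-5-bromo-3-methylpent-1-yne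
Product: 30 (3R)-2,5-dibromo-3-methylpent-1-ene, via bromoalkenylborane 29 (not isolated)
Conditions: B-bromo-9-BBN (1.1 equiv), CH2Cl2, 0 °C → rt; then AcOH
Reagents that add atoms: 9-bromo-9-borabicyclo[3.3.1]nonane, BrB1C2CCCC1CCC2
Why: Syn Markovnikov bromoboration of the terminal alkyne followed by protodeboronation gives the 2-bromo-1-alkene (the future C18 methylidene); the alkyl bromide and C17 are untouched.

Step 19
Reactants: 27 (3R)-5-iodo-2,3-dimethylpent-1-ene; 30 (3R)-2,5-dibromo-3-methylpent-1-ene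
Product: 32 (3R,7R)-9-bromo-2,3,7-trimethyl-6-methylidenenon-1-ene, via alkylzinc iodide 31 (not isolated)
Conditions: 27, Zn dust, LiCl, THF, 40 °C; then 30, PdCl2(dppf) (3 mol%), THF, 50 °C
Reagents that add atoms: none
Why: Negishi coupling; zerovalent palladium inserts into the alkenyl C–Br bond far faster than into the primary alkyl C–Br bond, forming C18–C19 with the methylidene already in place and no stereocentre touched.

Step 20
Reactants: 32 (3R,7R)-9-bromo-2,3,7-trimethyl-6-methylidenenon-1-ene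
Product: 33 (5R,9R)-5,9,10-trimethyl-6-methylideneundec-10-en-1-yne
Conditions: LiC≡CH·H2NCH2CH2NH2, DMSO, 0 °C → rt
Reagents that add atoms: lithium acetylide, [Li]C#C
Why: SN2 alkylation of acetylide by the primary bromide in a dipolar aprotic solvent brings in C2 and C3.

Step 21
Reactants: 33 (5R,9R)-5,9,10-trimethyl-6-methylideneundec-10-en-1-yne
Product: 36 (2E,6R,10R)-3,6,10,11-tetramethyl-7-methylidenedodeca-2,11-dien-1-ol, via alkenylalane 34 (not isolated), via lithium alanate 35 (not isolated)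
Conditions: AlMe3 (2 equiv), Cp2ZrCl2 (0.25 equiv), CH2Cl2, rt; then n-BuLi, THF, −78 °C; (CH2O)n, → rt; 1 M HCl
Reagents that add atoms: trimethylaluminium, C[Al](C)C; paraformaldehyde (as formaldehyde), C=O
Why: Negishi carboalumination is syn and alkyne-selective (1,1-disubstituted alkenes do not react), and hydroxymethylation of the ate complex with retention gives the E trisubstituted allylic alcohol.

Step 22
Reactants: 36 (2E,6R,10R)-3,6,10,11-tetramethyl-7-methylidenedodeca-2,11-dien-1-ol
Product: 37 diethyl (2E,6R,10R)-3,6,10,11-tetramethyl-7-methylidenedodeca-2,11-dien-1-yl phosphate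
Conditions: ClP(O)(OEt)2, Et3N, DMAP (cat.), CH2Cl2, 0 °C
Reagents that add atoms: diethyl chlorophosphate, CCOP(=O)(Cl)OCC
Why: O-phosphorylation of the primary allylic alcohol gives the leaving group needed for copper-catalysed SN2′ substitution.

Step 23
Reactants: 21 (3R,5R,6R)-1,3,4,4,6-pentamethyl-5-[(3S)-3-methylpent-4-yn-1-yl]cyclohex-1-ene; 37 diethyl (2E,6R,10R)-3,6,10,11-tetramethyl-7-methylidenedodeca-2,11-dien-1-yl phosphate
Product: 38 (3S,6R,10R)-3-{(1E,3S)-3-methyl-5-[(1R,2R,5R)-2,3,5,6,6-pentamethylcyclohex-3-en-1-yl]pent-1-en-1-yl}-3,6,10,11-tetramethyl-7-methylidenedodeca-1,11-diene (CNP0157304.1)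
Conditions: CuCl (5 mol%), enantiopure 4,5-diphenylimidazolinium salt with N-(2,6-diethylphenyl) and N-(2-sulfonatophenyl) groups (5.5 mol%), LiOtBu (1.5 equiv), (EtO)2MeSiH (1.5 equiv, slow addition), 21 (1.2 equiv), THF, 22 °C
Reagents that add atoms: none
Why: Proposed new method: a monovalent copper hydride carrying the chiral sulfonate-bridged N-heterocyclic carbene (from CuCl, the imidazolinium salt, LiOtBu and the silane) adds syn and anti-Markovnikov across the terminal alkyne of 21 to give an (E)-alkenylcopper, which attacks the γ-carbon (C3) of (E)-phosphate 37 by SN2′ oxidative addition anti to the phosphate and reductive elimination, the lithium-bridged sulfonate–phosphate contact fixing one enantiotopic face so that the C3–C4 bond, the vinyl group and the quaternary centre (3S) form together, after which LiOtBu and the silane turn the copper phosphate back into the hydride; the closest known reactions are the achiral NHC–copper hydride hydroallylation of terminal alkynes with simple allyl phosphates and the NHC–copper-catalysed enantioselective allylic substitution of trisubstituted allylic phosphates with preformed alkenylaluminium or alkenyl–B(pin) reagents, and the new element is their merger on an α-branched aliphatic alkyne and a γ,γ-dialkyl phosphate to form an all-carbon quaternary stereocentre.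

**Compound list**

1 | 3-methylideneoxolan-2-one (α-methylene-γ-butyrolactone) | C=C1CCOC1=O | starting material
2 | (3S)-3-methyloxolan-2-one | O=C1[C@@H](C)CCO1 | intermediate
3 | (3S)-3-methyloxolan-2-ol (lactol, both anomers) | OC1[C@@H](C)CCO1 | intermediate
4 | (3S)-3-methylpent-4-yn-1-ol | C#C[C@@H](C)CCO | intermediate
5 | (3S)-5-bromo-3-methylpent-1-yne | C#C[C@@H](C)CCBr | intermediate
6 | lithium (3S)-5-bromo-3-methylpent-1-yn-1-ide | [Li]C#C[C@@H](C)CCBr | intermediate
7 | [(3S)-5-bromo-3-methylpent-1-yn-1-yl]tri(propan-2-yl)silane | CC(C)[Si](C(C)C)(C(C)C)C#C[C@@H](C)CCBr | intermediate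
8 | 2-methylpropanal (isobutyraldehyde) | CC(C)C=O | starting material
9 | but-3-en-2-one (methyl vinyl ketone) | CC(=O)C=C | starting material
10 | 4,4-dimethylcyclohex-2-en-1-one | CC1(C)CCC(=O)C=C1 | intermediate
11 | 4,4-dimethylcyclohexa-2,5-dien-1-one | CC1(C)C=CC(=O)C=C1 | intermediate
12 | methylzinc (3R)-3,4,4-trimethylcyclohexa-1,5-dien-1-olate | C[Zn]OC1=C[C@@H](C)C(C)(C)C=C1 | intermediate
13 | (5R)-4,4,5-trimethylcyclohex-2-en-1-one | O=C1C=CC(C)(C)[C@H](C)C1 | intermediate
14 | {(3S)-3-methyl-5-[tri(propan-2-yl)silyl]pent-4-yn-1-yl}magnesium bromide | CC(C)[Si](C(C)C)(C(C)C)C#C[C@@H](C)CC[Mg]Br | intermediate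
15 | trimethyl{[(3R,5R)-4,4,5-trimethyl-3-{(3S)-3-methyl-5-[tri(propan-2-yl)silyl]pent-4-yn-1-yl}cyclohex-1-en-1-yl]oxy}silane | CC(C)[Si](C(C)C)(C(C)C)C#C[C@@H](C)CC[C@@H]1C=C(O[Si](C)(C)C)C[C@@H](C)C1(C)C | intermediate
16 | lithium (3R,5R)-4,4,5-trimethyl-3-{(3S)-3-methyl-5-[tri(propan-2-yl)silyl]pent-4-yn-1-yl}cyclohex-1-en-1-olate | CC(C)[Si](C(C)C)(C(C)C)C#C[C@@H](C)CC[C@@H]1C=C(O[Li])C[C@@H](C)C1(C)C | intermediate
17 | (2R,3R,5R)-2,4,4,5-tetramethyl-3-{(3S)-3-methyl-5-[tri(propan-2-yl)silyl]pent-4-yn-1-yl}cyclohexan-1-one | CC(C)[Si](C(C)C)(C(C)C)C#C[C@@H](C)CC[C@@H]1[C@@H](C)C(=O)C[C@@H](C)C1(C)C | intermediate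
18 | lithium (3R,5R,6R)-3,4,4,6-tetramethyl-5-{(3S)-3-methyl-5-[tri(propan-2-yl)silyl]pent-4-yn-1-yl}cyclohex-1-en-1-olate | CC(C)[Si](C(C)C)(C(C)C)C#C[C@@H](C)CC[C@@H]1[C@@H](C)C(O[Li])=C[C@@H](C)C1(C)C | intermediate
19 | (3R,5R,6R)-3,4,4,6-tetramethyl-5-{(3S)-3-methyl-5-[tri(propan-2-yl)silyl]pent-4-yn-1-yl}cyclohex-1-en-1-yl trifluoromethanesulfonate | CC(C)[Si](C(C)C)(C(C)C)C#C[C@@H](C)CC[C@@H]1[C@@H](C)C(OS(=O)(=O)C(F)(F)F)=C[C@@H](C)C1(C)C | intermediate
20 | {(3S)-3-methyl-5-[(1R,2R,5R)-2,3,5,6,6-pentamethylcyclohex-3-en-1-yl]pent-1-yn-1-yl}tri(propan-2-yl)silane | CC(C)[Si](C(C)C)(C(C)C)C#C[C@@H](C)CC[C@@H]1[C@@H](C)C(C)=C[C@@H](C)C1(C)C | intermediate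
21 | (3R,5R,6R)-1,3,4,4,6-pentamethyl-5-[(3S)-3-methylpent-4-yn-1-yl]cyclohex-1-ene | C#C[C@@H](C)CC[C@@H]1[C@@H](C)C(C)=C[C@@H](C)C1(C)C | intermediate
22 | (3R)-3-methyloxolan-2-one | O=C1[C@H](C)CCO1 | intermediate
23 | (3R)-3-methyloxolan-2-ol (lactol, both anomers) | OC1[C@H](C)CCO1 | intermediate
24 | (3R)-3-methylpent-4-yn-1-ol | C#C[C@H](C)CCO | intermediate
25 | {[(3R,4E)-5-(dimethylalumanyl)-3,4-dimethylpent-4-en-1-yl]oxy}dimethylalumane | C[Al](C)/C=C(\C)[C@H](C)CCO[Al](C)C | intermediate
26 | (3R)-3,4-dimethylpent-4-en-1-ol | C=C(C)[C@H](C)CCO | intermediate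
27 | (3R)-5-iodo-2,3-dimethylpent-1-ene | C=C(C)[C@H](C)CCI | intermediate
28 | (3R)-5-bromo-3-methylpent-1-yne | C#C[C@H](C)CCBr | intermediate
29 | 9-[(1Z,3R)-2,5-dibromo-3-methylpent-1-en-1-yl]-9-borabicyclo[3.3.1]nonane | B1(/C=C(\Br)[C@H](C)CCBr)C2CCCC1CCC2 | intermediate
30 | (3R)-2,5-dibromo-3-methylpent-1-ene | C=C(Br)[C@H](C)CCBr | intermediate
31 | [(3R)-3,4-dimethylpent-4-en-1-yl]zinc iodide | C=C(C)[C@H](C)CC[Zn]I | intermediate
32 | (3R,7R)-9-bromo-2,3,7-trimethyl-6-methylidenenon-1-ene | BrCC[C@@H](C)C(=C)CC[C@@H](C)C(=C)C | intermediate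
33 | (5R,9R)-5,9,10-trimethyl-6-methylideneundec-10-en-1-yne | C#CCC[C@@H](C)C(=C)CC[C@@H](C)C(=C)C | intermediate
34 | dimethyl[(1E,5R,9R)-2,5,9,10-tetramethyl-6-methylideneundeca-1,10-dien-1-yl]alumane | C[Al](C)/C=C(\C)CC[C@@H](C)C(=C)CC[C@@H](C)C(=C)C | intermediate
35 | lithium butyldimethyl[(1E,5R,9R)-2,5,9,10-tetramethyl-6-methylideneundeca-1,10-dien-1-yl]aluminate | [Li+].CCCC[Al-](C)(C)/C=C(\C)CC[C@@H](C)C(=C)CC[C@@H](C)C(=C)C | intermediate
36 | (2E,6R,10R)-3,6,10,11-tetramethyl-7-methylidenedodeca-2,11-dien-1-ol | OC/C=C(\C)CC[C@@H](C)C(=C)CC[C@@H](C)C(=C)C | intermediate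
37 | diethyl (2E,6R,10R)-3,6,10,11-tetramethyl-7-methylidenedodeca-2,11-dien-1-yl phosphate | CCOP(=O)(OCC)OC/C=C(\C)CC[C@@H](C)C(=C)CC[C@@H](C)C(=C)C | intermediate
38 | (3S,6R,10R)-3-{(1E,3S)-3-methyl-5-[(1R,2R,5R)-2,3,5,6,6-pentamethylcyclohex-3-en-1-yl]pent-1-en-1-yl}-3,6,10,11-tetramethyl-7-methylidenedodeca-1,11-diene (CNP0157304.1) | C=C[C@@](C)(/C=C/[C@@H](C)CC[C@@H]1[C@@H](C)C(C)=C[C@@H](C)C1(C)C)CC[C@@H](C)C(=C)CC[C@@H](C)C(=C)C | target

**Totals and risks**

Total step count: 23. Longest linear sequence: 10 steps (1, 2, 3, 4, 8, 9, 10, 11, 12, 23).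

Three steps most likely to fail:

Step 23 (the proposed hydroallylation). The copper hydride may reduce phosphate 37 directly, the alkyne may rest as a copper acetylide, and the face selectivity at C3 decides a diastereomer ratio that cannot be corrected later. Fallback with known chemistry: setting out from 21, Cp2Zr(H)Cl-catalysed hydroboration with pinacolborane (CH2Cl2, rt) gives the (E)-alkenyl pinacol boronate 2-{(1E,3S)-3-methyl-5-[(1R,2R,5R)-2,3,5,6,6-pentamethylcyclohex-3-en-1-yl]pent-1-en-1-yl}-4,4,5,5-tetramethyl-1,3,2-dioxaborolane F1. F1 and 37 are then joined by the established NHC–copper-catalysed enantioselective allylic substitution of alkenyl–B(pin) reagents (CuCl 5 mol%, the same sulfonate imidazolinium salt, NaOMe 1.5 equiv, THF, 60 °C). This forms the same C3–C4 bond by boron-to-copper transmetalation with no hydride present and comes back to the route at 38.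

Step 8 (conjugate addition at the neopentyl β-carbon). The β-carbon sits next to the gem-dimethyl carbon, so the addition may stall or give a poor trans:cis ratio, and the organomagnesium reagent must be made from a valuable bromide. Fallback: setting out from 7 and 13, a nickel-catalysed reductive conjugate addition (NiCl2(dme) 5 mol%, neocuproine 5 mol%, Mn powder, Et3SiCl, DMF, 40 °C) couples the alkyl bromide with the enone through a silyloxyallyl-nickel intermediate without any preformed organometallic. It gives the triethylsilyl enol ether triethyl{[(3R,5R)-4,4,5-trimethyl-3-{(3S)-3-methyl-5-[tri(propan-2-yl)silyl]pent-4-yn-1-yl}cyclohex-1-en-1-yl]oxy}silane F2. MeLi in THF converts F2 into lithium enolate 16, where the route is rejoined, and methylation as in step 9 gives 17.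

Step 9 (enolate methylation). Enolate equilibration to the C12 side, double methylation or O-methylation can erode yield at this hindered position. Fallback: setting out from 15, Furukawa-modified Simmons–Smith cyclopropanation (Et2Zn, CH2I2, CH2Cl2, 0 °C) attacks the silyl enol ether anti to the C9 chain and gives the siloxycyclopropane 3,4,4-trimethyl-5-{(3S)-3-methyl-5-[tri(propan-2-yl)silyl]pent-4-yn-1-yl}-1-(trimethylsilyloxy)bicyclo[4.1.0]heptane (cyclopropane CH2 trans to the chain) F3. NaOH in MeOH/H2O then opens the cyclopropane at the C11–CH2 bond (Conia α-methylation), which delivers exactly one methyl at C10 and comes back to the route at 17.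

Further compounds
F1 | step 23 | 2-{(1E,3S)-3-methyl-5-[(1R,2R,5R)-2,3,5,6,6-pentamethylcyclohex-3-en-1-yl]pent-1-en-1-yl}-4,4,5,5-tetramethyl-1,3,2-dioxaborolane | CC1(C)OB(/C=C/[C@@H](C)CC[C@@H]2[C@@H](C)C(C)=C[C@@H](C)C2(C)C)OC1(C)C
F2 | step 8 | triethyl{[(3R,5R)-4,4,5-trimethyl-3-{(3S)-3-methyl-5-[tri(propan-2-yl)silyl]pent-4-yn-1-yl}cyclohex-1-en-1-yl]oxy}silane | CC(C)[Si](C(C)C)(C(C)C)C#C[C@@H](C)CC[C@@H]1C=C(O[Si](CC)(CC)CC)C[C@@H](C)C1(C)C
F3 | step 9 | 3,4,4-trimethyl-5-{(3S)-3-methyl-5-[tri(propan-2-yl)silyl]pent-4-yn-1-yl}-1-(trimethylsilyloxy)bicyclo[4.1.0]heptane, cyclopropane CH2 trans to the chain | CC(C)[Si](C(C)C)(C(C)C)C#C[C@@H](C)CC[C@@H]1[C@H]2C[C@@]2(O[Si](C)(C)C)C[C@@H](C)C1(C)C
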